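The route rests on cutting ring C of the lower flavan-3,4-diol unit at C4a–C4 and C2–C3, which excises C3–C4 with its cis-diol as an enediol two-carbon unit. In the forward sense an aryl oxocarbenium ion on the lower phenol oxygen O1 takes up 2,2-dimethyl-1,3-dioxole in an enantioselective oxa-Povarov [4+2] cycloaddition. This one operation closes ring C, forms both bonds and sets the all-cis C2/C3/C4 array; it exploits the aryl ether O1–C8a, whose only free ortho carbon is C4a. The precursor is the α-acetoxy ether of 4-benzyloxybenzaldehyde with the O1 phenol of a fully protected 2,4-trans 4-arylflavan, itself made by Friedel–Crafts coupling of an (S)-flavan-4-ol with 2-O-benzylpyrogallol.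

Key step: step 10

Assumption: 2,2-dimethyl-1,3-dioxole (17) is taken as a purchasable catalogue enol ether.
Remark: flavan numbering is used for both units (upper = 4-arylflavan, lower = flavan-3,4-diol). The CIP descriptors at upper C4 (S or R) and lower C3 change with the protecting groups; the geometry does not.

Step 1
Reactants: 1 1-(2,3,4-trihydroxyphenyl)ethan-1-one (gallacetophenone)
Product: 2 1-[3,4-bis(benzyloxy)-2-hydroxyphenyl]ethan-1-one
Conditions: BnBr (2.1 equiv), K2CO3 (2.2 equiv), acetone, reflux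
Reagents that add atoms: benzyl bromide, BrCc1ccccc1
Why: Williamson etherification in which the 2-OH, held in a hydrogen bond to the ketone, stays free while the 3- and 4-OH groups are benzylated.

Step 2
Reactants: 2 1-[3,4-bis(benzyloxy)-2-hydroxyphenyl]ethan-1-one
Product: 4 7,8-bis(benzyloxy)-4H-chromen-4-one, via enaminone 3 (not isolated)
Conditions: Me2NCH(OMe)2, toluene, 100 °C; then conc. HCl, CH2Cl2, 40 °C
Reagents that add atoms: N,N-dimethylformamide dimethyl acetal, COC(OC)N(C)C
Why: enaminone formation at the methyl ketone followed by acid-promoted addition–elimination of the phenol (enaminone chromone synthesis), which benzyl ethers should tolerate.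

Step 3
Reactants: 4 7,8-bis(benzyloxy)-4H-chromen-4-one; 5 4-(benzyloxy)phenylboronic acid
Product: 6 (2S)-7,8-bis(benzyloxy)-2-[4-(benzyloxy)phenyl]chroman-4-one
Conditions: Pd(OCOCF3)2 (5 mol %), (R)-4-tert-butyl-2-(pyridin-2-yl)-4,5-dihydrooxazole (6 mol %), NH4PF6 (30 mol %), H2O (5 equiv), ClCH2CH2Cl, 60 °C
Reagents that add atoms: none
Why: asymmetric conjugate addition of an arylboronic acid to a chromone by a cationic divalent palladium–pyridinooxazoline catalyst, whose tert-butyl group directs aryl transfer to one face of C2; the (R)-ligand is the antipode expected to give the 2S flavanone.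

Step 4
Reactants: 6 (2S)-7,8-bis(benzyloxy)-2-[4-(benzyloxy)phenyl]chroman-4-one
Product: 7 (2S,4S)-7,8-bis(benzyloxy)-2-[4-(benzyloxy)phenyl]chroman-4-ol (2,4-cis)
Conditions: NaBH4, MeOH/THF, 0 °C
Reagents that add atoms: none
Why: borohydride reduction with axial hydride delivery to the half-chair bearing an equatorial 2-aryl group, which should give the 2,4-cis alcohol (this centre is ionised in step 6 in any case).

Step 5
Reactants: 8 benzene-1,2,3-triol (pyrogallol)
Product: 9 2-(benzyloxy)benzene-1,3-diol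
Conditions: BnBr (1.0 equiv), Li2CO3 (1.2 equiv), DMF, 45 °C
Reagents that add atoms: benzyl bromide, BrCc1ccccc1
Why: Williamson etherification under mono-deprotonation, the central OH being the most acidic because its phenoxide is flanked by two hydrogen-bond donors.

Step 6
Reactants: 7 (2S,4S)-flavan-4-ol; 9 2-(benzyloxy)benzene-1,3-diol
Product: 10 2-(benzyloxy)-4-{(2S,4S)-7,8-bis(benzyloxy)-2-[4-(benzyloxy)phenyl]chroman-4-yl}benzene-1,3-diol (2,4-trans)
Conditions: 9 (3 equiv), BF3·OEt2 (0.3 equiv), 4 Å MS, CH2Cl2/1,4-dioxane (4:1), −20 °C → 0 °C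
Reagents that add atoms: none
Why: Friedel–Crafts benzylation through the flavan-4-yl cation (stabilised by O1 and the para 7-OBn), in which the symmetric resorcinol 9 can react only at its equivalent C4/C6 positions and axial attack anti to the equatorial 2-aryl group should give the 2,4-trans isomer; excess 9 suppresses double alkylation.

Step 7
Reactants: 10 2,4-trans 4-arylflavan diol
Product: 12 benzyl 2-(benzyloxy)-3-[(tert-butyldimethylsilyl)oxy]-6-{(2S,4R)-7,8-bis(benzyloxy)-2-[4-(benzyloxy)phenyl]chroman-4-yl}phenyl carbonate, via silyl ether 11 (not isolated)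
Conditions: TBSCl (1.05 equiv), Et3N, DMAP (10 mol %), CH2Cl2, 0 °C; then CbzCl (1.5 equiv), Et3N, 0 °C → rt
Reagents that add atoms: tert-butyldimethylsilyl chloride, CC(C)(C)[Si](C)(C)Cl; benzyl chloroformate, O=C(Cl)OCc1ccccc1
Why: steric differentiation by silylation then acylation, the bulky silyl chloride taking the phenol with a free ortho position (future O1) and the remaining phenol, flanked by OBn and the flavanyl group, then being converted to the carbonate.

Step 8
Reactants: 12 silyl ether carbonate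
Product: 13 benzyl 2-(benzyloxy)-3-hydroxy-6-{(2S,4R)-7,8-bis(benzyloxy)-2-[4-(benzyloxy)phenyl]chroman-4-yl}phenyl carbonate
Conditions: Bu4NF (1.1 equiv), AcOH (1.1 equiv), THF, 0 °C
Reagents that add atoms: none
Why: fluoride-induced cleavage of the aryl silyl ether, buffered with acetic acid so that no free phenoxide attacks the aryl carbonate.

Step 9
Reactants: 14 4-(benzyloxy)benzaldehyde; 13 phenol carbonate
Product: 16 {2-(benzyloxy)-3-[(benzyloxycarbonyl)oxy]-4-[(2S,4R)-7,8-bis(benzyloxy)-2-(4-(benzyloxy)phenyl)chroman-4-yl]phenoxy}[4-(benzyloxy)phenyl]methyl acetate (both epimers at the acetal carbon), via chloro acetate 15 (not isolated)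
Conditions: 14 (1.3 equiv), AcCl (1.2 equiv), ZnCl2 (2 mol %), CH2Cl2, 0 °C → rt, volatiles removed; then 13, i-Pr2NEt, CH2Cl2, −30 °C → 0 °C
Reagents that add atoms: acetyl chloride, CC(Cl)=O
Why: addition of the acyl chloride to the aldehyde gives the α-chlorobenzyl acetate, whose ionisable C–Cl bond is displaced by the phenol (SN1-type O-alkylation, as in acyloxyalkyl ether formation); the configuration of the acetal carbon is irrelevant because it is ionised next.

Step 10
Reactants: 16 α-acetoxy ether; 17 2,2-dimethyl-1,3-dioxole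
Product: 19 benzyl (2R,3S,4R)-8-(benzyloxy)-2-[4-(benzyloxy)phenyl]-6-{(2S,4R)-7,8-bis(benzyloxy)-2-[4-(benzyloxy)phenyl]chroman-4-yl}-3,4-(isopropylidenedioxy)chroman-7-yl carbonate (2,3-cis-3,4-cis), via oxocarbenium ion pair 18 (not isolated)
Conditions: (R)-3,3'-bis(2,4,6-triisopropylphenyl)-1,1'-binaphthyl-2,2'-diyl N-triflylphosphoramide (10 mol %), 17 (4 equiv), 5 Å MS, toluene, −60 °C → −30 °C
Reagents that add atoms: none
Why: Proposed new method: the chiral N-triflylphosphoramide protonates the acetate of 16, acetic acid leaves and the E-configured aryl oxocarbenium ion 18 forms as a contact ion pair with the phosphoramidate; its cationic 2-oxadiene (C4a=C8a–O1=C2) adds the electron-rich dioxole 17 in an inverse-electron-demand [4+2] cycloaddition (oxa-Povarov reaction), C2–C3 forming ahead of C4–C4a, and loss of the C4a proton restores the arene and the catalyst. The closest known reaction types are the SnCl4-promoted oxa-Povarov reaction of aryl oxocarbenium ions with alkenes and the chiral-phosphoric-acid-catalysed Povarov reaction of the aza analogues; control of an aryl oxocarbenium [4+2] by a chiral counter-anion is the part not yet shown. The one ring closed is ring C of the lower unit, by [4+2] cycloaddition (in the stepwise limit a Friedel–Crafts attack of C4a on the dioxolanyl oxocarbenium, 6-exo-trig with respect to that cation). C3 and C4 are cis because both oxygens come from the cis ring-fused dioxole, C2 is cis to them because 17 approaches endo to the E-oxocarbenium (aryl group outside), and the absolute configuration (the 2R,3R,4R array of the target; 3S by CIP in the acetonide) is fixed by the anion, which shields one face of the ion pair, the remote upper unit having no say; should the (R)-acid favour the mirror face, its (S)-antipode is used. Regioselectivity is secured because C4a is the only unsubstituted carbon ortho to O1 (C8 bears OBn), the acetate leaving group secures ionisation toward the aryloxy-substituted cation, and the O7 carbonate keeps the benzylic C4–O bond of 19 from re-ionising under the acid.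

Step 11
Reactants: 19 all-cis acetonide
Product: 20 benzyl (2R,3R,4R)-8-(benzyloxy)-2-[4-(benzyloxy)phenyl]-6-{(2S,4R)-7,8-bis(benzyloxy)-2-[4-(benzyloxy)phenyl]chroman-4-yl}-3,4-dihydroxychroman-7-yl carbonate
Conditions: AcOH/H2O/THF (4:1:1), 45 °C
Reagents that add atoms: none
Why: acid hydrolysis of the isopropylidene acetal through the tertiary dioxolanyl oxocarbenium, while heterolysis of the benzylic C4–O bond is disfavoured because the para oxygen O7 is acylated and C3 carries oxygen, so the cis-diol should be released without epimerisation.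

Step 12
Reactants: 20 protected diol
Product: 21 (2R,3R,4R)-6-[(2S,4S)-7,8-dihydroxy-2-(4-hydroxyphenyl)chroman-4-yl]-2-(4-hydroxyphenyl)chroman-3,4,7,8-tetrol (CNP0209379.1)
Conditions: H2 (1 atm), 20% Pd(OH)2/C, degassed THF/MeOH (1:1), rt, filtration under argon
Reagents that add atoms: none
Why: hydrogenolysis of the five benzyl ethers and the benzyl carbonate (which loses CO2) under neutral conditions, under which the secondary benzylic C4–OH and the pyran C2–O bonds should be retained as in debenzylations of catechin-type flavans.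

Compound list
1 | 1-(2,3,4-trihydroxyphenyl)ethan-1-one (gallacetophenone) | CC(=O)c1ccc(O)c(O)c1O | starting material
2 | 1-[3,4-bis(benzyloxy)-2-hydroxyphenyl]ethan-1-one | CC(=O)c1ccc(OCc2ccccc2)c(OCc2ccccc2)c1O | intermediate
3 | (E)-1-[3,4-bis(benzyloxy)-2-hydroxyphenyl]-3-(dimethylamino)prop-2-en-1-one | CN(C)/C=C/C(=O)c1ccc(OCc2ccccc2)c(OCc2ccccc2)c1O | intermediate
4 | 7,8-bis(benzyloxy)-4H-chromen-4-one | O=C1C=COc2c1ccc(OCc1ccccc1)c2OCc1ccccc1 | intermediate
5 | 4-(benzyloxy)phenylboronic acid | OB(O)c1ccc(OCc2ccccc2)cc1 | starting material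
6 | (2S)-7,8-bis(benzyloxy)-2-[4-(benzyloxy)phenyl]chroman-4-one | O(Cc5ccccc5)c1ccc([C@@H]2CC(=O)c3ccc(OCc5ccccc5)c(OCc5ccccc5)c3O2)cc1 | intermediate
7 | (2S,4S)-7,8-bis(benzyloxy)-2-[4-(benzyloxy)phenyl]chroman-4-ol (2,4-cis) | O(Cc5ccccc5)c1ccc([C@@H]2C[C@H](O)c3ccc(OCc5ccccc5)c(OCc5ccccc5)c3O2)cc1 | intermediate
8 | benzene-1,2,3-triol (pyrogallol) | Oc1cccc(O)c1O | starting material
9 | 2-(benzyloxy)benzene-1,3-diol | Oc1cccc(O)c1OCc1ccccc1 | intermediate
10 | 2-(benzyloxy)-4-{(2S,4S)-7,8-bis(benzyloxy)-2-[4-(benzyloxy)phenyl]chroman-4-yl}benzene-1,3-diol (2,4-trans) | O(Cc5ccccc5)c1ccc([C@@H]2C[C@@H](c3ccc(c(OCc5ccccc5)c3O)O)c3ccc(OCc5ccccc5)c(OCc5ccccc5)c3O2)cc1 | intermediate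
11 | 2-(benzyloxy)-3-[(tert-butyldimethylsilyl)oxy]-6-{(2S,4S)-7,8-bis(benzyloxy)-2-[4-(benzyloxy)phenyl]chroman-4-yl}phenol | O(Cc5ccccc5)c1ccc([C@@H]2C[C@@H](c3ccc(c(OCc5ccccc5)c3O)O[Si](C)(C)C(C)(C)C)c3ccc(OCc5ccccc5)c(OCc5ccccc5)c3O2)cc1 | intermediate
12 | benzyl 2-(benzyloxy)-3-[(tert-butyldimethylsilyl)oxy]-6-{(2S,4R)-7,8-bis(benzyloxy)-2-[4-(benzyloxy)phenyl]chroman-4-yl}phenyl carbonate | O(Cc5ccccc5)c1ccc([C@@H]2C[C@@H](c3ccc(c(OCc5ccccc5)c3OC(=O)OCc5ccccc5)O[Si](C)(C)C(C)(C)C)c3ccc(OCc5ccccc5)c(OCc5ccccc5)c3O2)cc1 | intermediate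
13 | benzyl 2-(benzyloxy)-3-hydroxy-6-{(2S,4R)-7,8-bis(benzyloxy)-2-[4-(benzyloxy)phenyl]chroman-4-yl}phenyl carbonate | O(Cc5ccccc5)c1ccc([C@@H]2C[C@@H](c3ccc(c(OCc5ccccc5)c3OC(=O)OCc5ccccc5)O)c3ccc(OCc5ccccc5)c(OCc5ccccc5)c3O2)cc1 | intermediate
14 | 4-(benzyloxy)benzaldehyde | O=Cc1ccc(OCc2ccccc2)cc1 | starting material
15 | [4-(benzyloxy)phenyl](chloro)methyl acetate | CC(=O)OC(Cl)c1ccc(OCc2ccccc2)cc1 | intermediate
16 | {2-(benzyloxy)-3-[(benzyloxycarbonyl)oxy]-4-[(2S,4R)-7,8-bis(benzyloxy)-2-(4-(benzyloxy)phenyl)chroman-4-yl]phenoxy}[4-(benzyloxy)phenyl]methyl acetate (both epimers at the acetal carbon) | O(Cc5ccccc5)c1ccc([C@@H]2C[C@@H](c3ccc(c(OCc5ccccc5)c3OC(=O)OCc5ccccc5)OC(OC(C)=O)c3ccc(OCc5ccccc5)cc3)c3ccc(OCc5ccccc5)c(OCc5ccccc5)c3O2)cc1 | intermediate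
17 | 2,2-dimethyl-1,3-dioxole | CC1(C)OC=CO1 | starting material
18 | aryl oxocarbenium ion from 16 ([4-(benzyloxy)benzylidene]aryloxonium cation, paired with the chiral phosphoramidate) | O(Cc5ccccc5)c1ccc([C@@H]2C[C@@H](c3ccc(c(OCc5ccccc5)c3OC(=O)OCc5ccccc5)[O+]=Cc3ccc(OCc5ccccc5)cc3)c3ccc(OCc5ccccc5)c(OCc5ccccc5)c3O2)cc1 | intermediate
19 | benzyl (2R,3S,4R)-8-(benzyloxy)-2-[4-(benzyloxy)phenyl]-6-{(2S,4R)-7,8-bis(benzyloxy)-2-[4-(benzyloxy)phenyl]chroman-4-yl}-3,4-(isopropylidenedioxy)chroman-7-yl carbonate (2,3-cis-3,4-cis) | O(Cc5ccccc5)c1ccc([C@@H]2C[C@@H](c3cc4c(c(OCc5ccccc5)c3OC(=O)OCc5ccccc5)O[C@H](c3ccc(OCc5ccccc5)cc3)[C@H](OC6(C)C)[C@@H]4O6)c3ccc(OCc5ccccc5)c(OCc5ccccc5)c3O2)cc1 | intermediate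
20 | benzyl (2R,3R,4R)-8-(benzyloxy)-2-[4-(benzyloxy)phenyl]-6-{(2S,4R)-7,8-bis(benzyloxy)-2-[4-(benzyloxy)phenyl]chroman-4-yl}-3,4-dihydroxychroman-7-yl carbonate | O(Cc5ccccc5)c1ccc([C@@H]2C[C@@H](c3cc4c(c(OCc5ccccc5)c3OC(=O)OCc5ccccc5)O[C@H](c3ccc(OCc5ccccc5)cc3)[C@H](O)[C@@H]4O)c3ccc(OCc5ccccc5)c(OCc5ccccc5)c3O2)cc1 | intermediate
21 | (2R,3R,4R)-6-[(2S,4S)-7,8-dihydroxy-2-(4-hydroxyphenyl)chroman-4-yl]-2-(4-hydroxyphenyl)chroman-3,4,7,8-tetrol (CNP0209379.1) | Oc1ccc([C@@H]2C[C@@H](c3cc4c(c(O)c3O)O[C@H](c3ccc(O)cc3)[C@H](O)[C@@H]4O)c3ccc(O)c(O)c3O2)cc1 | target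

Total step count: 12.
Longest linear sequence: 11 steps (steps 1, 2, 3, 4, 6, 7, 8, 9, 10, 11, 12; step 5 is a side branch).

Steps most likely to fail

1. Step 10 (Proposed new method). The chiral ion pair may discriminate the two faces of the oxocarbenium poorly, or turnover of the acid may stall through acetic acid build-up or uncatalysed ionisation. The fallback uses known chemistry and gives up catalyst control in favour of separation. Starting from 16, the oxa-Povarov reaction is run with stoichiometric SnCl4 and 17 in CH2Cl2 at −78 °C. It should give the endo adduct 19 together with the all-cis diastereomer carrying the mirror-image lower ring F1. The two are diastereomers because the upper unit is enantiopure, so they are separated by chromatography or preparative HPLC. The fallback returns to the route at 19.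

2. Step 9. Acetyl transfer from 15 to the phenol may compete with O-alkylation, or the acid-labile acetoxy ether may be lost on isolation. The fallback sets out from 13 and 14 and uses a benzotriazole leaving group. Aldehyde 14, 1H-benzotriazole and SOCl2 give 1-{[4-(benzyloxy)phenyl](chloro)methyl}-1H-benzotriazole F2. Phenol 13 is O-alkylated with it (Cs2CO3, MeCN, rt) to the base-stable and chromatography-stable benzotriazolyl ether F3. This is ionised with SnCl4 (loss of benzotriazolide) in the presence of 17, as in the fallback for step 10. The fallback returns to the route at 19.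

3. Step 3. Carbopalladation of the electron-rich 7,8-dialkoxychromone may be slow, with protodeboronation of 5 competing, or the enantioselectivity may be insufficient. The fallback sets out from 2 and 14. Claisen–Schmidt condensation (KOH, EtOH, rt) gives the 2'-hydroxychalcone F4. Oxa-Michael cyclisation (NaOAc, EtOH, reflux) gives the racemic flavanone F5. Kinetic resolution by asymmetric transfer hydrogenation with RuCl[(S,S)-TsDPEN](p-cymene) and HCO2H/Et3N, stopped near half conversion, should reduce the 2S enantiomer faster and give the (2S,4S)-alcohol directly; the unreacted 2R ketone is removed by chromatography. The fallback returns to the route at 7 and bypasses 4 and 6.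

Further compounds
F1 | step 10 | benzyl (2S,3R,4S)-8-(benzyloxy)-2-[4-(benzyloxy)phenyl]-6-{(2S)-7,8-bis(benzyloxy)-2-[4-(benzyloxy)phenyl]chroman-4-yl}-3,4-(isopropylidenedioxy)chroman-7-yl carbonate (all-cis diastereomer of 19 with the mirror-image lower ring) | O(Cc5ccccc5)c1ccc([C@@H]2C[C@@H](c3cc4c(c(OCc5ccccc5)c3OC(=O)OCc5ccccc5)O[C@@H](c3ccc(OCc5ccccc5)cc3)[C@@H](OC6(C)C)[C@H]4O6)c3ccc(OCc5ccccc5)c(OCc5ccccc5)c3O2)cc1
F2 | step 9 | 1-{[4-(benzyloxy)phenyl](chloro)methyl}-1H-benzotriazole | ClC(c1ccc(OCc2ccccc2)cc1)n1nnc2ccccc12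
F3 | step 9 | benzyl 3-{(1H-benzotriazol-1-yl)[4-(benzyloxy)phenyl]methoxy}-2-(benzyloxy)-6-{(2S)-7,8-bis(benzyloxy)-2-[4-(benzyloxy)phenyl]chroman-4-yl}phenyl carbonate (2,4-trans; both epimers at the acetal carbon) | O(Cc5ccccc5)c1ccc([C@@H]2C[C@@H](c3ccc(c(OCc5ccccc5)c3OC(=O)OCc5ccccc5)OC(n6nnc7ccccc67)c3ccc(OCc5ccccc5)cc3)c3ccc(OCc5ccccc5)c(OCc5ccccc5)c3O2)cc1
F4 | step 3 | (E)-1-[3,4-bis(benzyloxy)-2-hydroxyphenyl]-3-[4-(benzyloxy)phenyl]prop-2-en-1-one | O=C(/C=C/c1ccc(OCc2ccccc2)cc1)c1ccc(OCc2ccccc2)c(OCc2ccccc2)c1O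
F5 | step 3 | racemic 7,8-bis(benzyloxy)-2-[4-(benzyloxy)phenyl]chroman-4-one | O=C1CC(c2ccc(OCc3ccccc3)cc2)Oc2c1ccc(OCc1ccccc1)c2OCc1ccccc1
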